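**Retrosynthetic overview**
- Target 12 ⇐ fully O-alkylated biflavone 10 by one BCl3 deprotection (three benzyl ethers and the peri 5-OMe of chromone A).
- 10 ⇐ acyclic bis(1,3-diketone) 8 by two C–O ring closures in one operation (O1–C8a of each pyranone, an ortho-alkoxy group as leaving group); chromone B is taken to close first, then the 2,3-diarylchromone A.
- 8 ⇐ ester 5 + tris(benzyloxy)acetophenone 7 (Claisen condensation).
- 5 ⇐ deoxybenzoin 3 + aroyl chloride 4 (C-aroylation); 3 ⇐ ketone 1 + aryl bromide 2 (α-arylation).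

Assumption: the SMILES has no stereocentre and defines no axial configuration, so the target is treated as achiral and no stereocontrol is needed.

**Step 1**
Reactants: 1 1-(2,4,6-trimethoxyphenyl)ethan-1-one; 2 methyl 3-bromo-4-methoxybenzoate
Product: 3 methyl 4-methoxy-3-[2-oxo-2-(2,4,6-trimethoxyphenyl)ethyl]benzoate
Conditions: Pd2(dba)3 (1.5 mol %), Xantphos (3.6 mol %), K3PO4 (2.5 equiv), 1 (1.2 equiv), toluene, 90 °C
Reagents that add atoms: none
Why: Palladium-catalysed ketone α-arylation (Buchwald–Hartwig type), in which the methyl-ketone enolate couples with the aryl bromide at zerovalent palladium, K3PO4 spares the methyl ester, and the ortho-methoxy group of the bromide together with the wide-bite-angle ligand stops the reaction at mono-arylation.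

**Step 2**
Reactants: 3 methyl 4-methoxy-3-[2-oxo-2-(2,4,6-trimethoxyphenyl)ethyl]benzoate; 4 4-(benzyloxy)benzoyl chloride
Product: 5 methyl 3-[1-(4-(benzyloxy)phenyl)-1,3-dioxo-3-(2,4,6-trimethoxyphenyl)propan-2-yl]-4-methoxybenzoate
Conditions: MgBr2·OEt2 (2.5 equiv), i-Pr2NEt (3 equiv), CH2Cl2, 0 °C → rt; 1 M HCl work-up
Reagents that add atoms: none
Why: Soft-enolisation C-acylation (crossed Claisen-type), in which MgBr2 chelates the ketone and its ortho-methoxy group so that the amine deprotonates the benzylic CH2, and the magnesium enolate is aroylated at carbon and held as its chelate against further acylation; the new CH centre is racemic, labile and becomes sp2 in step 5.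

**Step 3**
Reactants: 6 1-(2,4,6-trihydroxyphenyl)ethan-1-one
Product: 7 1-[2,4,6-tris(benzyloxy)phenyl]ethan-1-one
Conditions: BnBr (3.6 equiv), K2CO3 (4 equiv), DMF, 70 °C
Reagents that add atoms: benzyl bromide, BrCc1ccccc1
Why: Williamson etherification, in which the acyl group damps C-benzylation of the phloroglucinol ring and warm DMF drives the two chelated ortho-hydroxyls to react.

**Step 4**
Reactants: 5 methyl 3-[1-(4-(benzyloxy)phenyl)-1,3-dioxo-3-(2,4,6-trimethoxyphenyl)propan-2-yl]-4-methoxybenzoate; 7 1-[2,4,6-tris(benzyloxy)phenyl]ethan-1-one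
Product: 8 1-[4-(benzyloxy)phenyl]-2-{2-methoxy-5-[3-oxo-3-(2,4,6-tris(benzyloxy)phenyl)propanoyl]phenyl}-3-(2,4,6-trimethoxyphenyl)propane-1,3-dione
Conditions: NaH (4 equiv), THF, reflux, slow addition of 7 (1.3 equiv); then 1 M HCl
Reagents that add atoms: none
Why: Crossed Claisen condensation, in which NaH first turns the triaryl diketone of 5 into its inert enolate (protecting it from retro-Claisen cleavage), and the enolate of the hindered, non-self-condensing methyl ketone 7 then attacks the methyl ester and the product is drawn off as its diketonate.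

**Step 5**
Reactants: 8 1-[4-(benzyloxy)phenyl]-2-{2-methoxy-5-[3-oxo-3-(2,4,6-tris(benzyloxy)phenyl)propanoyl]phenyl}-3-(2,4,6-trimethoxyphenyl)propane-1,3-dione
Product: 10 2-[4-(benzyloxy)phenyl]-3-{5-[5,7-bis(benzyloxy)-4-oxo-4H-chromen-2-yl]-2-methoxyphenyl}-5,7-dimethoxy-4H-chromen-4-one, via mono-cyclised chromone B diketone 9 (not isolated)
Conditions: 3,6-di-tert-butyl-9-mesityl-10-phenylacridinium tetrafluoroborate (5 mol %), ClCH2CH2Cl/(CF3)2CHOH 4:1, 0.02 M, 456 nm LEDs, Ar, 30 °C
Reagents that add atoms: none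
Why: Proposed new method: an intramolecular, redox-neutral cation-radical-accelerated SNAr ring closure, not reported to my knowledge, in which the excited acridinium (about +2.0 V vs SCE) oxidises the most electron-rich ring of each half (the 2,4,6-trialkoxybenzoyl group, about +1.6–1.7 V), the enol or carbonyl oxygen of the neighbouring aroyl group adds to the ipso carbon of an ortho-alkoxy group (the only position it can reach, the twisted aryl ketone holding it over the ring face), and electron return from the acridine radical followed by E1cB loss of BnOH (first closure) or MeOH (second closure) gives the aromatic γ-pyrone; the closest known reaction types are the intermolecular acridinium-photocatalysed SNAr of alkoxyarenes with azoles and amines and the thermal closure of 2-hydroxy-2'-methoxybenzophenones to xanthones with loss of methanol.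

**Step 6**
Reactants: 10 2-[4-(benzyloxy)phenyl]-3-{5-[5,7-bis(benzyloxy)-4-oxo-4H-chromen-2-yl]-2-methoxyphenyl}-5,7-dimethoxy-4H-chromen-4-one
Product: 12 3-[5-(5,7-dihydroxy-4-oxo-4H-chromen-2-yl)-2-methoxyphenyl]-5-hydroxy-2-(4-hydroxyphenyl)-7-methoxy-4H-chromen-4-one, via debenzylated 5-O-methyl ether 11 (not isolated)
Conditions: BCl3 (1 M in CH2Cl2, 12 equiv), C6HMe5 (10 equiv), CH2Cl2, −78 °C → rt; MeOH quench, aqueous work-up
Reagents that add atoms: none
Why: Lewis-acid ether cleavage, in which BCl3 with pentamethylbenzene as benzyl-cation trap removes the three benzyl ethers at low temperature and on warming cleaves only the methoxy group chelated to the C4 carbonyl (5-OMe of chromone A), leaving the 7-OMe and the anisole OMe intact.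

**Compound list**
1 | 1-(2,4,6-trimethoxyphenyl)ethan-1-one | CC(=O)c1c(OC)cc(OC)cc1OC | starting material
2 | methyl 3-bromo-4-methoxybenzoate | COC(=O)c1ccc(OC)c(Br)c1 | starting material
3 | methyl 4-methoxy-3-[2-oxo-2-(2,4,6-trimethoxyphenyl)ethyl]benzoate | COC(=O)c1ccc(OC)c(CC(=O)c2c(OC)cc(OC)cc2OC)c1 | intermediate
4 | 4-(benzyloxy)benzoyl chloride | O=C(Cl)c1ccc(OCc2ccccc2)cc1 | starting material
5 | methyl 3-[1-(4-(benzyloxy)phenyl)-1,3-dioxo-3-(2,4,6-trimethoxyphenyl)propan-2-yl]-4-methoxybenzoate (racemic, labile CH) | COC(=O)c1ccc(OC)c(C(C(=O)c2c(OC)cc(OC)cc2OC)C(=O)c2ccc(OCc3ccccc3)cc2)c1 | intermediate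
6 | 1-(2,4,6-trihydroxyphenyl)ethan-1-one (sold as the monohydrate, dried before use) | CC(=O)c1c(O)cc(O)cc1O | starting material
7 | 1-[2,4,6-tris(benzyloxy)phenyl]ethan-1-one | CC(=O)c1c(OCc2ccccc2)cc(OCc2ccccc2)cc1OCc1ccccc1 | intermediate
8 | 1-[4-(benzyloxy)phenyl]-2-{2-methoxy-5-[3-oxo-3-(2,4,6-tris(benzyloxy)phenyl)propanoyl]phenyl}-3-(2,4,6-trimethoxyphenyl)propane-1,3-dione (racemic, labile CH; the unsubstituted diketone is largely enolised) | COc1ccc(C(=O)CC(=O)c2c(OCc3ccccc3)cc(OCc3ccccc3)cc2OCc2ccccc2)cc1C(C(=O)c1c(OC)cc(OC)cc1OC)C(=O)c1ccc(OCc2ccccc2)cc1 | intermediate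
9 | 1-[4-(benzyloxy)phenyl]-2-{5-[5,7-bis(benzyloxy)-4-oxo-4H-chromen-2-yl]-2-methoxyphenyl}-3-(2,4,6-trimethoxyphenyl)propane-1,3-dione (racemic, labile CH; formed in the flask) | COc1ccc(-c2cc(=O)c3c(OCc4ccccc4)cc(OCc4ccccc4)cc3o2)cc1C(C(=O)c1c(OC)cc(OC)cc1OC)C(=O)c1ccc(OCc2ccccc2)cc1 | intermediate
10 | 2-[4-(benzyloxy)phenyl]-3-{5-[5,7-bis(benzyloxy)-4-oxo-4H-chromen-2-yl]-2-methoxyphenyl}-5,7-dimethoxy-4H-chromen-4-one | COc1cc(OC)c2c(=O)c(-c3cc(-c4cc(=O)c5c(OCc6ccccc6)cc(OCc6ccccc6)cc5o4)ccc3OC)c(-c3ccc(OCc4ccccc4)cc3)oc2c1 | intermediate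
11 | 3-[5-(5,7-dihydroxy-4-oxo-4H-chromen-2-yl)-2-methoxyphenyl]-2-(4-hydroxyphenyl)-5,7-dimethoxy-4H-chromen-4-one (formed in the flask) | COc1cc(OC)c2c(=O)c(-c3cc(-c4cc(=O)c5c(O)cc(O)cc5o4)ccc3OC)c(-c3ccc(O)cc3)oc2c1 | intermediate
12 | 3-[5-(5,7-dihydroxy-4-oxo-4H-chromen-2-yl)-2-methoxyphenyl]-5-hydroxy-2-(4-hydroxyphenyl)-7-methoxy-4H-chromen-4-one | COc1cc(O)c2c(=O)c(-c3cc(-c4cc(=O)c5c(O)cc(O)cc5o4)ccc3OC)c(-c3ccc(O)cc3)oc2c1 | target

**Step count and risks**
Total steps: 6. Longest linear sequence: 5 (steps 1, 2, 4, 5, 6); step 3 is a one-step side branch.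

Step 5 (the new photochemical double ring closure) is the most likely to fail. The risks are enol oxidation without cyclisation, attack at the central anisole ring to give a benzofuran, oxidative loss of benzyl groups, or a stall at 9. The fallback uses known chemistry only and sets out from 8. BCl3 (10 equiv) with pentamethylbenzene in CH2Cl2 (−78 → 0 °C) removes all four benzyl ethers and, by chelation, one ortho-methoxy group of the trimethoxybenzoyl unit. This gives 1-(2-hydroxy-4,6-dimethoxyphenyl)-3-(4-hydroxyphenyl)-2-{2-methoxy-5-[3-oxo-3-(2,4,6-trihydroxyphenyl)propanoyl]phenyl}propane-1,3-dione F1. Classical acid cyclodehydration of both ortho-hydroxyaryl diketones (AcOH, catalytic H2SO4, 95 °C) then gives 11, where the fallback comes back to the route. The warm BCl3 stage of step 6 finishes to 12.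

Step 4 (Claisen condensation on an ester that is deactivated by the para-methoxy group and carries a base-sensitive triaryl diketone) is the second risk. The fallback sets out from 5 and replaces the ester electrophile by an activated acyl donor. LiI in refluxing EtOAc cleaves the methyl ester at the methyl carbon, and acidification gives 3-[1-(4-(benzyloxy)phenyl)-1,3-dioxo-3-(2,4,6-trimethoxyphenyl)propan-2-yl]-4-methoxybenzoic acid F2. 1,1'-Carbonyldiimidazole in THF converts it into 1-[4-(benzyloxy)phenyl]-2-[5-(1H-imidazole-1-carbonyl)-2-methoxyphenyl]-3-(2,4,6-trimethoxyphenyl)propane-1,3-dione F3. The preformed lithium enolate of 7 (LiN(SiMe3)2, 3.3 equiv, THF, −78 → 0 °C; the first equivalent deprotonates the diketone) is then acylated by F3 to give 8, where the fallback comes back to the route.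

Step 2 (C- versus O-aroylation of a hindered deoxybenzoin enolate) is the third risk. The fallback sets out from 3 and swaps acylation for aldol addition and oxidation. The lithium enolate of 3 (LiN(SiMe3)2, THF, −78 °C) adds to commercial 4-(benzyloxy)benzaldehyde to give methyl 3-[1-(4-(benzyloxy)phenyl)-1-hydroxy-3-oxo-3-(2,4,6-trimethoxyphenyl)propan-2-yl]-4-methoxybenzoate F4 (both diastereomers, racemic). Dess–Martin periodinane in CH2Cl2 oxidises the carbinol to the diketone 5, where the fallback comes back to the route.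

**Further compounds**
F1 | step 5 | 1-(2-hydroxy-4,6-dimethoxyphenyl)-3-(4-hydroxyphenyl)-2-{2-methoxy-5-[3-oxo-3-(2,4,6-trihydroxyphenyl)propanoyl]phenyl}propane-1,3-dione | COc1ccc(C(=O)CC(=O)c2c(O)cc(O)cc2O)cc1C(C(=O)c1c(O)cc(OC)cc1OC)C(=O)c1ccc(O)cc1
F2 | step 4 | 3-[1-(4-(benzyloxy)phenyl)-1,3-dioxo-3-(2,4,6-trimethoxyphenyl)propan-2-yl]-4-methoxybenzoic acid | COc1ccc(C(=O)O)cc1C(C(=O)c1c(OC)cc(OC)cc1OC)C(=O)c1ccc(OCc2ccccc2)cc1
F3 | step 4 | 1-[4-(benzyloxy)phenyl]-2-[5-(1H-imidazole-1-carbonyl)-2-methoxyphenyl]-3-(2,4,6-trimethoxyphenyl)propane-1,3-dione | COc1ccc(C(=O)n2ccnc2)cc1C(C(=O)c1c(OC)cc(OC)cc1OC)C(=O)c1ccc(OCc2ccccc2)cc1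
F4 | step 2 | methyl 3-[1-(4-(benzyloxy)phenyl)-1-hydroxy-3-oxo-3-(2,4,6-trimethoxyphenyl)propan-2-yl]-4-methoxybenzoate (diastereomer mixture) | COC(=O)c1ccc(OC)c(C(C(=O)c2c(OC)cc(OC)cc2OC)C(O)c2ccc(OCc3ccccc3)cc2)c1
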